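**Retrosynthetic overview**
1. The strategy rests on ring C, the 2,4-dihydroxy-6-methylbenzoyl (orsellinoyl) unit on O4 of ring B. Its carbons C1–C6 plus the ester carbonyl and the methyl are a folded 3,5,7-trioxooctanoyl chain, so the ring C1–C6 bond (chain C2–C7) is cut and ring C is formed last, on the intact A–B depside.
2. The aryl 3,5,7-trioxooctanoate is disconnected at its ester C–O bond into the A–B phenol and the acylketene released from 6-(2,4-dioxopentyl)-2,2-dimethyl-1,3-dioxin-4-one.
3. The A–B depside link is made by TFAA esterification of 4-(benzyloxy)-2-methoxy-6-methylbenzoic acid with methyl orsellinate at its free O4; rings A and B both come from methyl orsellinate and are never constructed.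
4. The diketo-dioxinone comes from 2,2,6-trimethyl-1,3-dioxin-4-one by two successive Claisen C-acylations.

Key step: step 9

Remark: the target has no stereocentre and no hindered axis, so "single enantiomer" is taken to mean the achiral compound as drawn and no step needs stereocontrol.
Remark: enolates pre-formed in a separate operation are numbered as intermediates; salts that exist only until work-up are written in their neutral form.

Step 1
Reactants: 1 methyl orsellinate (methyl 2,4-dihydroxy-6-methylbenzoate); 2 benzyl bromide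
Product: 3 methyl 4-(benzyloxy)-2-hydroxy-6-methylbenzoate
Conditions: BnBr (1.05 equiv), K2CO3, acetone, reflux
Reagents that add atoms: benzyl bromide (compound 2), BrCc1ccccc1
Why: Williamson etherification should be selective for O4, because the 4-OH is para to the ester, more acidic and not hydrogen-bonded, whereas the 2-OH is chelated to the ester carbonyl.

Step 2
Reactants: 3 methyl 4-(benzyloxy)-2-hydroxy-6-methylbenzoate
Product: 4 methyl 4-(benzyloxy)-2-methoxy-6-methylbenzoate
Conditions: MeI (excess), K2CO3, DMF, 60 °C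
Reagents that add atoms: iodomethane, CI
Why: With O4 blocked, the chelated 2-OH is methylated by Williamson etherification under more forcing conditions that leave the methyl ester and benzyl ether untouched.

Step 3
Reactants: 4 methyl 4-(benzyloxy)-2-methoxy-6-methylbenzoate
Product: 5 4-(benzyloxy)-2-methoxy-6-methylbenzoic acid
Conditions: KOH, DMSO/H2O (4:1), 90 °C; then cold 1 M HCl to pH 2
Reagents that add atoms: potassium hydroxide, [K+].[OH-]
Why: Saponification of the di-ortho-substituted ester is slow but should go to completion with poorly solvated hydroxide in aqueous DMSO; both ethers are inert and cold acidification avoids decarboxylation of the electron-rich acid.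

Step 4
Reactants: 5 4-(benzyloxy)-2-methoxy-6-methylbenzoic acid; 1 methyl orsellinate
Product: 7 methyl 4-{[4-(benzyloxy)-2-methoxy-6-methylbenzoyl]oxy}-2-hydroxy-6-methylbenzoate, via mixed trifluoroacetic anhydride 6 (not isolated)
Conditions: TFAA (4 equiv), toluene, 0 °C to rt; aq. NaHCO3 work-up
Reagents that add atoms: none
Why: In this classical depside esterification TFAA converts the hindered acid into mixed anhydride 6, an acylium source stabilised by the ortho and para alkoxy groups, which should acylate the free 4-OH of 1 in preference to the chelated 2-OH.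

Step 5
Reactants: 7 methyl 4-{[4-(benzyloxy)-2-methoxy-6-methylbenzoyl]oxy}-2-hydroxy-6-methylbenzoate
Product: 8 methyl 2-hydroxy-4-[(4-hydroxy-2-methoxy-6-methylbenzoyl)oxy]-6-methylbenzoate (A–B phenol)
Conditions: H2 (1 atm), 10% Pd/C, EtOAc, rt
Reagents that add atoms: none
Why: Catalytic hydrogenolysis cleaves only the benzyl aryl ether; the depside ester, methyl ester and methyl ether are stable to these conditions.

Step 6
Reactants: 9 2,2,6-trimethyl-4H-1,3-dioxin-4-one
Product: 11 2,2-dimethyl-6-(2-oxopropyl)-4H-1,3-dioxin-4-one, via lithium dienolate 10 (not isolated)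
Conditions: LiHMDS (1.1 equiv), THF, −78 °C; AcCl (0.55 equiv), −78 to −20 °C; 1 M HCl quench
Reagents that add atoms: acetyl chloride, CC(Cl)=O
Why: Vinylogous deprotonation of the 6-methyl group gives dienolate 10, which undergoes Claisen-type C-acylation at its γ-carbon; the half-equivalent of acetyl chloride lets the remaining dienolate deprotonate the more acidic product, and unreacted 9 is recovered.

Step 7
Reactants: 11 2,2-dimethyl-6-(2-oxopropyl)-4H-1,3-dioxin-4-one
Product: 13 6-(2,4-dioxopentyl)-2,2-dimethyl-4H-1,3-dioxin-4-one, via dilithium dianion 12 (not isolated)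
Conditions: LDA (2.3 equiv), THF, −78 °C; MeC(O)N(OMe)Me, −78 to −40 °C; 1 M HCl quench
Reagents that add atoms: N-methoxy-N-methylacetamide, CC(=O)N(C)OC
Why: Double deprotonation (doubly activated CH2 first, then the terminal CH3) gives dianion 12, whose more reactive terminal carbon attacks the Weinreb amide in a dianion Claisen condensation; the chelated tetrahedral adduct prevents over-addition.

Step 8
Reactants: 13 6-(2,4-dioxopentyl)-2,2-dimethyl-4H-1,3-dioxin-4-one; 8 A–B phenol
Product: 15 methyl 2-hydroxy-4-({2-methoxy-6-methyl-4-[(3,5,7-trioxooctanoyl)oxy]benzoyl}oxy)-6-methylbenzoate, via acylketene 14 (not isolated)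
Conditions: 13 (1.2 equiv), toluene, 110 °C, 1–2 h; concentrate and use crude
Reagents that add atoms: none
Why: Thermal retro-[4+2] fragmentation of the dioxinone expels acetone and gives acylketene 14, which should be captured by the free ring B O4–H to form the aryl β-keto ester as a keto–enol mixture, while the chelated ring A 2-OH stays a spectator.

Step 9
Reactants: 15 methyl 2-hydroxy-4-({2-methoxy-6-methyl-4-[(3,5,7-trioxooctanoyl)oxy]benzoyl}oxy)-6-methylbenzoate
Product: 17 methyl 4-({4-[(2,4-dihydroxy-6-methylbenzoyl)oxy]-2-methoxy-6-methylbenzoyl}oxy)-2-hydroxy-6-methylbenzoate (target), via aldol adduct 16 (not isolated)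
Conditions: Cs2CO3 (dried, 2 equiv), THF, 0 °C; then 1 M HCl to pH 1–2, 0 °C to rt
Reagents that add atoms: none
Why: Carbonate deprotonates the chain, and the enolate at C2 (between the aryl ester and the C3 ketone, made more acidic by the aryloxy group) adds to the C7 methyl ketone, forming chain bond C2–C7, which is the C1–C6 bond of ring C; acidification then drives loss of water from 16 and enolisation of the C3 and C5 carbonyls to the 2,4-dihydroxy-6-methylbenzoate. The closest known reaction type is the biomimetic aldol aromatisation of 3,5,7-triketo esters, made by acylketene capture, to resorcylates. Ring C is closed in a 6-(enolexo)-exo-trig mode. The two stereocentres of 16 are transient and vanish on aromatisation, so no stereocontrol is needed. The step needs the C2→C7 aldol to outrun lactonisation of the C5 enol oxygen onto C1, Claisen closure C6→C1 and E1cB reversion to the acylketene, all of which would expel the phenoxide of 8; the unhindered methyl ketone acceptor, a mild heterogeneous base at 0 °C and a medium free of alkoxide or hydroxide (which also spares both depside links and the methyl ester) should favour the aldol.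

**Compound list**
1 | methyl orsellinate (methyl 2,4-dihydroxy-6-methylbenzoate) | COC(=O)c1c(C)cc(O)cc1O | starting material
2 | benzyl bromide | BrCc1ccccc1 | starting material
3 | methyl 4-(benzyloxy)-2-hydroxy-6-methylbenzoate | COC(=O)c1c(C)cc(OCc2ccccc2)cc1O | intermediate
4 | methyl 4-(benzyloxy)-2-methoxy-6-methylbenzoate | COC(=O)c1c(C)cc(OCc2ccccc2)cc1OC | intermediate
5 | 4-(benzyloxy)-2-methoxy-6-methylbenzoic acid | OC(=O)c1c(C)cc(OCc2ccccc2)cc1OC | intermediate
6 | 4-(benzyloxy)-2-methoxy-6-methylbenzoic trifluoroacetic anhydride (not isolated) | O=C(OC(=O)C(F)(F)F)c1c(C)cc(OCc2ccccc2)cc1OC | intermediate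
7 | methyl 4-{[4-(benzyloxy)-2-methoxy-6-methylbenzoyl]oxy}-2-hydroxy-6-methylbenzoate | COC(=O)c1c(C)cc(OC(=O)c2c(C)cc(OCc3ccccc3)cc2OC)cc1O | intermediate
8 | methyl 2-hydroxy-4-[(4-hydroxy-2-methoxy-6-methylbenzoyl)oxy]-6-methylbenzoate (A–B phenol) | COC(=O)c1c(C)cc(OC(=O)c2c(C)cc(O)cc2OC)cc1O | intermediate
9 | 2,2,6-trimethyl-4H-1,3-dioxin-4-one | CC1=CC(=O)OC(C)(C)O1 | starting material
10 | lithium 2,2-dimethyl-6-methylidene-6H-1,3-dioxin-4-olate (dienolate of 9, not isolated) | [Li+].[O-]C1=CC(=C)OC(C)(C)O1 | intermediate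
11 | 2,2-dimethyl-6-(2-oxopropyl)-4H-1,3-dioxin-4-one | CC(=O)CC1=CC(=O)OC(C)(C)O1 | intermediate
12 | dilithium dianion of 11, deprotonated at the ring-adjacent CH2 and the terminal CH3 (not isolated) | [Li+].[Li+].C=C([O-])C=C1C=C([O-])OC(C)(C)O1 | intermediate
13 | 6-(2,4-dioxopentyl)-2,2-dimethyl-4H-1,3-dioxin-4-one | CC(=O)CC(=O)CC1=CC(=O)OC(C)(C)O1 | intermediate
14 | acylketene oct-1-ene-1,3,5,7-tetrone (not isolated) | CC(=O)CC(=O)CC(=O)C=C=O | intermediate
15 | methyl 2-hydroxy-4-({2-methoxy-6-methyl-4-[(3,5,7-trioxooctanoyl)oxy]benzoyl}oxy)-6-methylbenzoate (keto–enol mixture) | CC(=O)CC(=O)CC(=O)CC(=O)Oc1cc(C)c(C(=O)Oc2cc(C)c(C(=O)OC)c(O)c2)c(OC)c1 | intermediate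
16 | aldol adduct: the 2-hydroxy-2-methyl-4,6-dioxocyclohexane-1-carboxylate ester of phenol 8 (diastereomer and tautomer mixture, not isolated) | CC1(O)CC(=O)CC(=O)C1C(=O)Oc1cc(C)c(C(=O)Oc2cc(C)c(C(=O)OC)c(O)c2)c(OC)c1 | intermediate
17 | methyl 4-({4-[(2,4-dihydroxy-6-methylbenzoyl)oxy]-2-methoxy-6-methylbenzoyl}oxy)-2-hydroxy-6-methylbenzoate | COC(=O)c1c(C)cc(OC(=O)c2c(C)cc(OC(=O)c3c(C)cc(O)cc3O)cc2OC)cc1O | target

**Step count**
Total: 9 steps. Longest linear sequence: 7 steps (steps 1, 2, 3, 4, 5, 8, 9); the dioxinone branch (steps 6, 7) joins at step 8.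

**Steps most likely to fail**

Step 9 (key step). The enolised chain may close through oxygen (C5 enol oxygen onto the aryl ester carbonyl, giving a 4-hydroxy-2-pyranone) or through C6 (Claisen closure to an acetylphloroglucinol). Either path expels the A–B phenoxide. The aryl β-keto ester may also revert to the acylketene by E1cB loss of phenoxide, and adventitious hydroxide may cleave a depside link. Fallback: carry out the aldol aromatisation before the ester bond exists, where the carboxyl is locked in the acetonide and nothing can leave. The fallback sets out from 13 and 8. Et3N in CH2Cl2 at rt should convert 13, by the same intramolecular aldol and dehydration, into 7-hydroxy-2,2,5-trimethyl-4H-1,3-benzodioxin-4-one F1. Benzylation with 2 (K2CO3, acetone) gives 7-(benzyloxy)-2,2,5-trimethyl-4H-1,3-benzodioxin-4-one F2. Irradiation of F2 at 300 nm in CH2Cl2 in the presence of 8 releases acetone and the quinoketene 3-(benzyloxy)-5-methyl-6-(oxomethylidene)cyclohexa-2,4-dien-1-one F3, which has no internal escape route and should be captured by the ring B hydroxyl of 8 to give methyl 4-[(4-{[4-(benzyloxy)-2-hydroxy-6-methylbenzoyl]oxy}-2-methoxy-6-methylbenzoyl)oxy]-2-hydroxy-6-methylbenzoate F4. Hydrogenolysis (H2, Pd/C, EtOAc) then rejoins the route at 17.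

Step 8. Capture of the acylketene by the weakly nucleophilic, acyl-substituted phenol may be outrun by closure of the ketene onto its own C5 enol oxygen (2-pyranone formation) or by ketene dimerisation. Capture may also occur at the chelated ring A hydroxyl, and the product may not tolerate 110 °C. Fallback: form the B–C ester by classical acyl transfer from a protected orsellinic acid, with no ketene involved. The fallback sets out from 1 and 8. Methyl orsellinate 1 with excess 2 (K2CO3, DMF, 70 °C) gives methyl 2,4-bis(benzyloxy)-6-methylbenzoate F5. Saponification (KOH, aqueous DMSO, 90 °C) gives 2,4-bis(benzyloxy)-6-methylbenzoic acid F6. TFAA in toluene converts F6 into 2,4-bis(benzyloxy)-6-methylbenzoic trifluoroacetic anhydride F7, which acylates the ring B hydroxyl of 8 to give methyl 4-[(4-{[2,4-bis(benzyloxy)-6-methylbenzoyl]oxy}-2-methoxy-6-methylbenzoyl)oxy]-2-hydroxy-6-methylbenzoate F8. Hydrogenolysis (H2, Pd/C, EtOAc) rejoins the route at 17.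

Step 7. Dianion formation may be incomplete, the product may be quenched by proton transfer to unreacted dianion, the keto-dioxinone may self-condense or O-acylate, and the dioxinone enolate may fragment on warming. Fallback: magnesium-chelate C-acylation followed by decarboxylation, which needs no dianion. The fallback sets out from 9. Dienolate 10 (LiHMDS, THF, −78 °C) is acylated with allyl malonyl chloride to give allyl 4-(2,2-dimethyl-4-oxo-4H-1,3-dioxin-6-yl)-3-oxobutanoate F9. MgCl2, pyridine and acetyl chloride in CH2Cl2 at 0 °C acetylate the doubly activated methylene to give allyl 2-acetyl-4-(2,2-dimethyl-4-oxo-4H-1,3-dioxin-6-yl)-3-oxobutanoate F10. Pd(PPh3)4 (cat.) with morpholine in THF removes the allyl group, and the resulting 2-acetyl-4-(2,2-dimethyl-4-oxo-4H-1,3-dioxin-6-yl)-3-oxobutanoic acid F11 loses CO2 in the flask, rejoining the route at 13.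

**Further compounds**
F1 | step 9 | 7-hydroxy-2,2,5-trimethyl-4H-1,3-benzodioxin-4-one | CC1(C)OC(=O)c2c(C)cc(O)cc2O1
F2 | step 9 | 7-(benzyloxy)-2,2,5-trimethyl-4H-1,3-benzodioxin-4-one | CC1(C)OC(=O)c2c(C)cc(OCc3ccccc3)cc2O1
F3 | step 9 | 3-(benzyloxy)-5-methyl-6-(oxomethylidene)cyclohexa-2,4-dien-1-one (quinoketene, not isolated) | O=C=C1C(C)=CC(OCc2ccccc2)=CC1=O
F4 | step 9 | methyl 4-[(4-{[4-(benzyloxy)-2-hydroxy-6-methylbenzoyl]oxy}-2-methoxy-6-methylbenzoyl)oxy]-2-hydroxy-6-methylbenzoate | COC(=O)c1c(C)cc(OC(=O)c2c(C)cc(OC(=O)c3c(C)cc(OCc4ccccc4)cc3O)cc2OC)cc1O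
F5 | step 8 | methyl 2,4-bis(benzyloxy)-6-methylbenzoate | COC(=O)c1c(C)cc(OCc2ccccc2)cc1OCc1ccccc1
F6 | step 8 | 2,4-bis(benzyloxy)-6-methylbenzoic acid | OC(=O)c1c(C)cc(OCc2ccccc2)cc1OCc1ccccc1
F7 | step 8 | 2,4-bis(benzyloxy)-6-methylbenzoic trifluoroacetic anhydride (not isolated) | O=C(OC(=O)C(F)(F)F)c1c(C)cc(OCc2ccccc2)cc1OCc1ccccc1
F8 | step 8 | methyl 4-[(4-{[2,4-bis(benzyloxy)-6-methylbenzoyl]oxy}-2-methoxy-6-methylbenzoyl)oxy]-2-hydroxy-6-methylbenzoate | COC(=O)c1c(C)cc(OC(=O)c2c(C)cc(OC(=O)c3c(C)cc(OCc4ccccc4)cc3OCc5ccccc5)cc2OC)cc1O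
F9 | step 7 | allyl 4-(2,2-dimethyl-4-oxo-4H-1,3-dioxin-6-yl)-3-oxobutanoate | C=CCOC(=O)CC(=O)CC1=CC(=O)OC(C)(C)O1
F10 | step 7 | allyl 2-acetyl-4-(2,2-dimethyl-4-oxo-4H-1,3-dioxin-6-yl)-3-oxobutanoate | C=CCOC(=O)C(C(C)=O)C(=O)CC1=CC(=O)OC(C)(C)O1
F11 | step 7 | 2-acetyl-4-(2,2-dimethyl-4-oxo-4H-1,3-dioxin-6-yl)-3-oxobutanoic acid (not isolated) | OC(=O)C(C(C)=O)C(=O)CC1=CC(=O)OC(C)(C)O1
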